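Over 40 min the flask turns starting material into product on enzyme, while gas dissolves as second substrate, starting from none. You want the product at that time, and how near second substrate stands to saturation.

| setting | summer | dusk | flask |
|---|---|---|---|
| starting material | 7.4 mM | 16 mM | 11 mM |
| gas | 0.38 mM (held) | 0.38 mM (held) | 0.38 mM (held) |
| enzyme | 1.1 µM | 1.1 µM | 1.1 µM |
| remark | run made earlier | run made earlier |  |
| time |  |  | 40 min |

| run | time / min | product / % | starting material / % |
|---|---|---|---|
| summer | 6.00 | 2 | 101 |
| summer | 15.0 | 6 | 94 |
| summer | 30.0 | 13 | 86 |
| summer | 50.0 | 22 | 77 |
| dusk | 4.00 | 2 | 99 |
| dusk | 8.00 | 4 | 97 |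
| dusk | 20.0 | 1 | 94 |
| dusk | 50.0 | 9 | 87 |

(each reading ± 2 percentage points)

- how much product there is at 40 min, in percent of the starting material charged
- concentration of second substrate in solution at 40 min, in percent of saturation

- at the start none of the gas is in solution
- second substrate is what gas becomes in solution

Turn the last product reading of each run into a rate v, the concentration of product made per minute. The summer run gives 0.0326 mM/min. The dusk run, charged with about twice the starting material, gives 0.0288 mM/min. At the summer rate the dusk run should read 10.2 % at 50.0 min; it reads 9 %, and a reading scatters by 2 percentage points. So I read the rate as zero order in starting material, with each enzyme molecule working at its own pace.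

Call that pace T = v/E, with E the enzyme charged: 29.6 /min. This is the turnover number, product made per enzyme per minute. A constant rate, dP/dt = T·E, integrates to P = T·E·t, with P the product concentration and t the time. Is a lag needed? The summer line through the origin gives 2.64 % at 6.00 min and the reading is 2 %, so I subtract none. The flask's charge lies between those of the two runs, and its enzyme is theirs, so I expect 11.8 % of its charge as product.

Second substrate is poorly read. If gas passes into solution with a time constant τ, and second substrate is made as fast as it is used, its shortfall below saturation is vτ. I subtracted no lag at 6.00 min, so I try a τ as long as that time, which gives a shortfall of 51.4 % of saturation; my rough estimate is 48.6 % of saturation or above.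

The forecast stands lower on product, at 11.5 %, and puts second substrate at 60 %, adding that “this is a weak guess”.

The flask gives 12.1 % of product, with second substrate at 87.4 % of saturation.

    second substrate + starting complex ⇌ ternary complex (K = 2300 /M, k = 5.20 × 10⁵ /M/s)
    gas ⇌ second substrate, rate k2*(csat - [second substrate]) (kL = 0.710 /min)
    ternary complex ⇌ enzyme + product (K = 0.0260 M, k = 73.0 /min)
    starting material + enzyme ⇌ starting complex (K = 3500 /M, k = 28000 /M/s)

At 40.0 min the flask's enzyme stands 55.8 % as starting complex and 42.4 % as ternary complex, with 1.84 % free. Averaged over the 40 min and taken per enzyme charged, the flask's own turnover number comes to 30.2 /min. Carried to a neighbour flask with 0.0027 mM of enzyme, T gives 29.1 % of product; that neighbour gives 26.5 %, with its second substrate at 0.276 mM.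

Readings and results stem from a simulated flask with made-up constants; scatter was added.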